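**The constant.** Take the amber run's last electrophile reading and divide out the time and the nucleophile.

all flasks: electrophile 0.10 M

| charge | nucleophile | remark | time |
|---|---|---|---|
| amber | 1.2 equiv | run made earlier |  |
| Friday's | 2.00 equiv |  | 12 min |
| Tuesday's | 3.00 equiv |  | 12 min |

amber run (percent of the electrophile charged)

| time / min | electrophile / % | target / % |
|---|---|---|
| 2.00 | 93.6 | 2.8 |
| 4.00 | 88.2 | 6.4 |
| 6.00 | 84.1 | 8.1 |
| 8.00 | 77.5 | 9.0 |
| 10.0 | 75.0 | 12.4 |
| 12.0 | 71.9 | 14.2 |

(each reading ± 1 percentage point)

- a reading or a percentage of target counts all its forms, free or not
- what has gone from electrophile into another species counts as reacted, even if it can come back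
- a reading of electrophile is of its free form alone

- part of the electrophile that has reacted at the end, Friday's
- part of the electrophile that has reacted at the end, Tuesday's
- what raising the equivalents of nucleophile from its lowest to its highest value here does to the part of the electrophile that has reacted (changes below 5 percentage points count as none) (no change / it falls / it rises)

The amber run has lost 28.1% of its free electrophile at 12.0 min. That reading gives κ = 0.229 M⁻¹ min⁻¹, the loss constant: the pseudo-first-order rate constant for loss of free electrophile per unit concentration of nucleophile charged. It carries the scatter of that reading.

**Low end.** If nucleophile plays no part in the loss, both new flasks stay at the amber figure. But the last amber target reading is half of the loss read at that time, and I take it that target needs nucleophile, so I leave this end.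

**High end.** If the loss is first order in nucleophile held at its charge c, the part reacted after time t is 1 − exp(−κct). That gives 42.3% for Friday's flask and 56.2% for Tuesday's. If one nucleophile goes per electrophile lost, my estimate for Friday's flask spends 21.1% of its nucleophile charge, less than the 78.9% it leaves. So I commit to this end and expect a rise.

**The forecast.** It gives 40% for Friday's flask, 51% for Tuesday's, and "it rises", saying “I take intermediate values”. Its Tuesday figure stands below mine.

**The result.** Friday's flask gives 41.8% and Tuesday's 55.2%; from the lowest to the highest equivalents, it rises by 13 percentage points.

    electrophile + nucleophile → acid set free + target (k = 0.00220 M⁻¹ s⁻¹)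
    nucleophile + acid set free ⇌ protonated nucleophile, settled at all times (K = 69.0 M⁻¹)
    nucleophile + target → over-reaction product (k = 0.0110 M⁻¹ s⁻¹)
    electrophile + target ⇌ idle adduct, settled at all times (K = 450 M⁻¹)

**Neighbouring flask.** Take Tuesday's flask with 0.025 M of electrophile, a quarter of its charge, with the equivalents and the time held. The nucleophile concentration falls with it, so κ gives 18.6% reacted. The neighbouring flask gives 19.4%.

(The runs are simulated from invented constants, and the scatter is random.)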